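**Retrosynthetic overview**

1. Target 20 ⇐ silyl ether 19 ⇐ diol 17 ⇐ acetonide 16 ⇐ diol 14: C5–O desilylation, acetylation of the secondary C1–OH beside the tertiary C6–OH, acetal hydrolysis, and benzoylation of C2–OH and C7–OH.
2. 14 ⇐ acetonide ester 13 (LiAlH4) ⇐ silyl ether 11 (triethylsilyl ethers exchanged for an acetonide on the cis C1/C6 diol, leaving C2–OH as the only free hydroxyl) ⇐ hydroxy acid 9 (methyl ester, C5–O silylation) ⇐ allylboronate acid 8 (C5–B to C5–OH with retention).
3. Key disconnection 8 ⇐ lactone 5 by Ireland–Claisen ring contraction (makes C6–C5, breaks the ring O–C3 bond, places C3=C4). It rests on reading C7–C6(O)–C1(O)–C2(O)–C3 of the cyclohexene as C1–C5 of D-gluconic acid and C3=C4–C5 as an allyl unit on the carbinol carbon of its 1,5-lactone ring.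
4. 5 ⇐ D-glucono-1,5-lactone 1 by persilylation, direct Swern oxidation of the primary silyl ether and Takai–Utimoto boryl olefination with 4.
5. Ring order: the cyclohexene, the only ring of the target besides the phenyl groups, is made in step 4; the dioxolane ring of 13–16 is temporary.

Key step: step 4

Convention: carbocycles are numbered as in the target, C1 (OAc), C2 (OBz), C3=C4, C5 (secondary OH), C6 (tertiary OH), C7 (exocyclic carbon on C6). β is the ring face of the C1 and C6 oxygens; α is the face of the C2 and C5 oxygens and of C7. Bpin = 4,4,5,5-tetramethyl-1,3,2-dioxaborolan-2-yl. Numbered reactants are the compounds that deliver carbon to the target; other atom-donating reagents, and a second equivalent of a numbered reactant where one is built in, are given with SMILES in their steps.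

**Route**

Step 1
Reactants: 1 D-glucono-1,5-lactone
Product: 2 2,3,4,6-tetrakis-O-(triethylsilyl)-D-glucono-1,5-lactone
Conditions: Et3SiCl (4.5 equiv), imidazole, 4-(dimethylamino)pyridine (cat.), DMF, 0 → 23 °C
Reagents that add atoms: chlorotriethylsilane, CC[Si](Cl)(CC)CC
Why: Silyl ether formation with a silyl chloride and imidazole should cap all four hydroxyls without opening the δ-lactone or touching its four stereocentres.

Step 2
Reactants: 2 2,3,4,6-tetrakis-O-(triethylsilyl)-D-glucono-1,5-lactone
Product: 3 2,3,4-tris-O-(triethylsilyl)-D-glucono-1,5-lactone 6-aldehyde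
Conditions: (COCl)2, DMSO, CH2Cl2, −78 → −35 °C; then iPr2NEt, −78 → −20 °C; crude 3 used at once
Reagents that add atoms: none
Why: Under Swern conditions the chlorosulfonium reagent should attack only the unhindered primary silyl ether, whose oxygen passes from silicon to sulfur and is then oxidised to the aldehyde (direct Swern oxidation of a primary triethylsilyl ether), while the secondary silyl ethers stay and the hindered amine at low temperature should spare the C5 centre.

Step 3
Reactants: 3 2,3,4-tris-O-(triethylsilyl)-D-glucono-1,5-lactone 6-aldehyde; 4 2-(dichloromethyl)-4,4,5,5-tetramethyl-1,3,2-dioxaborolane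
Product: 5 (E)-6,7-dideoxy-7-Bpin-2,3,4-tris-O-(triethylsilyl)-D-gluco-hept-6-enono-1,5-lactone
Conditions: CrCl2 (8 equiv), LiI (4 equiv), THF, 23 °C
Reagents that add atoms: none
Why: Takai–Utimoto boryl olefination: the geminal dichromium reagent formed from 4 by divalent chromium adds to the aldehyde and eliminates to the (E)-alkenylboronate, and this non-basic reagent should tolerate the lactone, the silyl ethers and the α-oxygenated aldehyde.

Step 4
Reactants: 5 (E)-6,7-dideoxy-7-Bpin-2,3,4-tris-O-(triethylsilyl)-D-gluco-hept-6-enono-1,5-lactone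
Product: 8 5α-Bpin-1β,2α,6β-tris(triethylsilyloxy)cyclohex-3-ene-6α-carboxylic acid, via trimethylsilyl ketene acetal 6 (not isolated), via trimethylsilyl ester 7 (not isolated)
Conditions: LiN(iPr)2, Me3SiCl/Et3N, THF, −78 °C; then PhMe, 90 °C; then pH 7 buffer, THF, 23 °C
Reagents that add atoms: chlorotrimethylsilane, C[Si](C)(C)Cl (its Me3Si group is carried by 6 and 7 and is lost on hydrolysis; 8 keeps no reagent atom)
Why: LiN(iPr)2 removes the C2–H of the lactone and the Me3SiCl already present silylates the enolate on oxygen at −78 °C, before the C3 silyloxy group can be expelled, to give the endocyclic ketene acetal 6; on warming, 6 undergoes a concerted suprafacial [3,3] shift (Ireland–Claisen rearrangement) in which gluconate C2 bonds to the boron-bearing vinyl carbon, the ring O–C5 bond breaks and the C3=C4 alkene of the carbocycle appears, and mild hydrolysis of silyl ester 7 gives acid 8. The closest known reactions are the ester-enolate Claisen ring contraction of ω-alkenyl lactones and the Ireland–Claisen rearrangement of esters of 3-borylallyl alcohols to allylboronates. The cyclohexene is closed in the pericyclic step itself: because only two carbons (gluconate C3 and C4) link the reacting termini, the six-centre array is a bicyclo[2.2.2]octane-like boat, and the carbocycle arises by this ring contraction and not by an ionic cyclisation. C6 is set by the ring: the vinyl group can reach the ketene acetal only on the lactone face on which it stands, which puts the new C6–C5 bond there, the C6 oxygen cis to the C1 oxygen and the carboxyl on the α face. C5 is set by the alkene: in the boat the (E)-boryl substituent takes the outward position and ends cis to the carboxyl. The step needs O-silylation to outrun β-elimination (secured by the internal quench at low temperature) and the boat to be the only pathway (secured by the short tether, the fixed ketene acetal geometry and the (E)-alkene), while the absolute sense is relayed from the D-gluco centres.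

Step 5
Reactants: 8 5α-Bpin-1β,2α,6β-tris(triethylsilyloxy)cyclohex-3-ene-6α-carboxylic acid
Product: 9 5α-hydroxy-1β,2α,6β-tris(triethylsilyloxy)cyclohex-3-ene-6α-carboxylic acid
Conditions: NaBO3·4H2O, THF/H2O (1:1), 23 °C
Reagents that add atoms: sodium perborate, [Na+].[O-]B1OO1
Why: Oxidation of a pinacol boronate with perborate: the peroxoborate adds to boron and C5 shifts from boron to oxygen with retention and without allylic transposition, which should give the 5α-alcohol cis to the carboxyl group under conditions mild enough to keep all three triethylsilyl ethers.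

Step 6
Reactants: 9 5α-hydroxy-1β,2α,6β-tris(triethylsilyloxy)cyclohex-3-ene-6α-carboxylic acid
Product: 10 methyl 5α-hydroxy-1β,2α,6β-tris(triethylsilyloxy)cyclohex-3-ene-6α-carboxylate
Conditions: Me3SiCHN2, MeOH/PhMe (1:4), 0 °C
Reagents that add atoms: trimethylsilyldiazomethane, C[Si](C)(C)C=[N+]=[N-]
Why: Esterification of a carboxylic acid with trimethylsilyldiazomethane in methanol methylates only the carboxyl group, and the ester keeps the α-hydroxy acid out of the later acetal formation and serves as the handle for reduction to C7–OH.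

Step 7
Reactants: 10 methyl 5α-hydroxy-1β,2α,6β-tris(triethylsilyloxy)cyclohex-3-ene-6α-carboxylate
Product: 11 methyl 1β,2α,6β-tris(triethylsilyloxy)-5α-(triisopropylsilyloxy)cyclohex-3-ene-6α-carboxylate
Conditions: iPr3SiOTf, 2,6-lutidine, CH2Cl2, 0 → 23 °C
Reagents that add atoms: triisopropylsilyl trifluoromethanesulfonate, CC(C)[Si](OS(=O)(=O)C(F)(F)F)(C(C)C)C(C)C
Why: Silylation of the only free hydroxyl with a silyl triflate and a hindered pyridine base should give a C5 ether that outlasts the triethylsilyl ethers in acid and withstands hydride, acylation and the later acetal hydrolysis.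

Step 8
Reactants: 11 methyl 1β,2α,6β-tris(triethylsilyloxy)-5α-(triisopropylsilyloxy)cyclohex-3-ene-6α-carboxylate
Product: 13 methyl 2α-hydroxy-1β,6β-O-isopropylidene-5α-(triisopropylsilyloxy)cyclohex-3-ene-6α-carboxylate, via triol ester 12 (not isolated)
Conditions: p-toluenesulfonic acid monohydrate (cat.), MeOH, 23 °C; evaporate; then Me2C(OMe)2, acetone, 23 °C
Reagents that add atoms: 2,2-dimethoxypropane, COC(C)(C)OC
Why: Acid methanolysis should strip the three triethylsilyl ethers and spare the far slower-cleaving triisopropylsilyl ether, after which acid-catalysed isopropylidene acetal formation can engage only the cis C1/C6 diol, because the C1/C2 diol is trans and the carboxyl is blocked as its ester, so that C2–OH is left as the single free hydroxyl.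

Step 9
Reactants: 13 methyl 2α-hydroxy-1β,6β-O-isopropylidene-5α-(triisopropylsilyloxy)cyclohex-3-ene-6α-carboxylate
Product: 14 6α-(hydroxymethyl)-1β,6β-O-isopropylidene-5α-(triisopropylsilyloxy)cyclohex-3-en-2α-ol
Conditions: LiAlH4, THF, 0 °C
Reagents that add atoms: none
Why: Hydride reduction of the ester with LiAlH4 gives the C7 primary alcohol, so that the two free hydroxyls are exactly the positions that carry benzoates in the target, without touching the acetal, the silyl ether, the alkene or any stereocentre.

Step 10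
Reactants: 14 6α-(hydroxymethyl)-1β,6β-O-isopropylidene-5α-(triisopropylsilyloxy)cyclohex-3-en-2α-ol; 15 benzoyl chloride
Product: 16 2α-benzoyloxy-6α-(benzoyloxymethyl)-1β,6β-O-isopropylidene-5α-(triisopropylsilyloxy)cyclohex-3-ene
Conditions: BzCl (3 equiv), pyridine, 4-(dimethylamino)pyridine (cat.), CH2Cl2, 0 → 23 °C
Reagents that add atoms: benzoyl chloride (the second equivalent, which supplies the second benzoyl group; the first is reactant 15), O=C(Cl)c1ccccc1
Why: Acylation with the acid chloride under nucleophilic catalysis should esterify the only two free hydroxyls, the primary C7–OH and the secondary C2–OH, each taking one benzoyl group from one equivalent of benzoyl chloride.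

Step 11
Reactants: 16 2α-benzoyloxy-6α-(benzoyloxymethyl)-1β,6β-O-isopropylidene-5α-(triisopropylsilyloxy)cyclohex-3-ene
Product: 17 2α-benzoyloxy-6α-(benzoyloxymethyl)-5α-(triisopropylsilyloxy)cyclohex-3-ene-1β,6β-diol
Conditions: CF3CO2H/H2O (9:1), CH2Cl2, 0 °C
Reagents that add atoms: none
Why: Acid-catalysed hydrolysis of the isopropylidene acetal should free the C1/C6 diol at 0 °C, where the triisopropylsilyl ether and the benzoates should persist and acyl migration should be slow.

Step 12
Reactants: 17 2α-benzoyloxy-6α-(benzoyloxymethyl)-5α-(triisopropylsilyloxy)cyclohex-3-ene-1β,6β-diol; 18 acetic anhydride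
Product: 19 1β-acetoxy-2α-benzoyloxy-6α-(benzoyloxymethyl)-5α-(triisopropylsilyloxy)cyclohex-3-en-6β-ol
Conditions: Ac2O, pyridine, 4-(dimethylamino)pyridine (cat.), CH2Cl2, 0 °C
Reagents that add atoms: none
Why: Acetylation with the anhydride should occur only at the secondary C1–OH, because the tertiary C6–OH is too hindered to be acylated under these mild conditions (chemoselective esterification).

Step 13
Reactants: 19 1β-acetoxy-2α-benzoyloxy-6α-(benzoyloxymethyl)-5α-(triisopropylsilyloxy)cyclohex-3-en-6β-ol
Product: 20 HY-N2634, 1β-acetoxy-2α-benzoyloxy-6α-(benzoyloxymethyl)cyclohex-3-ene-5α,6β-diol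
Conditions: HF·pyridine, pyridine, THF, 0 → 23 °C
Reagents that add atoms: none
Why: Fluoride-mediated cleavage of the silyl ether under buffered, weakly acidic conditions should free C5–OH without ester hydrolysis or acyl migration.

**Compound list**

1 | D-glucono-1,5-lactone | O=C1O[C@H](CO)[C@@H](O)[C@H](O)[C@H]1O | starting material
2 | 2,3,4,6-tetrakis-O-(triethylsilyl)-D-glucono-1,5-lactone | O=C1O[C@H](CO[Si](CC)(CC)CC)[C@@H](O[Si](CC)(CC)CC)[C@H](O[Si](CC)(CC)CC)[C@H]1O[Si](CC)(CC)CC | intermediate
3 | 2,3,4-tris-O-(triethylsilyl)-D-glucono-1,5-lactone 6-aldehyde (gluconate C6 is CHO; D-gluco at C2–C5) | O=C1O[C@H](C=O)[C@@H](O[Si](CC)(CC)CC)[C@H](O[Si](CC)(CC)CC)[C@H]1O[Si](CC)(CC)CC | intermediate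
4 | 2-(dichloromethyl)-4,4,5,5-tetramethyl-1,3,2-dioxaborolane | ClC(Cl)B1OC(C)(C)C(C)(C)O1 | starting material
5 | (E)-6,7-dideoxy-7-Bpin-2,3,4-tris-O-(triethylsilyl)-D-gluco-hept-6-enono-1,5-lactone | O=C1O[C@H](/C=C/B2OC(C)(C)C(C)(C)O2)[C@@H](O[Si](CC)(CC)CC)[C@H](O[Si](CC)(CC)CC)[C@H]1O[Si](CC)(CC)CC | intermediate
6 | trimethylsilyl ketene acetal of 5 (endocyclic C1=C2 of the lactone; C3, C4, C5 as in 5) | C[Si](C)(C)OC1=C(O[Si](CC)(CC)CC)[C@@H](O[Si](CC)(CC)CC)[C@H](O[Si](CC)(CC)CC)[C@@H](/C=C/B2OC(C)(C)C(C)(C)O2)O1 | intermediate (not isolated)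
7 | trimethylsilyl ester of 8 | CC[Si](CC)(CC)O[C@H]1[C@H](O[Si](CC)(CC)CC)C=C[C@H](B2OC(C)(C)C(C)(C)O2)[C@]1(O[Si](CC)(CC)CC)C(=O)O[Si](C)(C)C | intermediate (not isolated)
8 | 5α-Bpin-1β,2α,6β-tris(triethylsilyloxy)cyclohex-3-ene-6α-carboxylic acid | CC[Si](CC)(CC)O[C@H]1[C@H](O[Si](CC)(CC)CC)C=C[C@H](B2OC(C)(C)C(C)(C)O2)[C@]1(O[Si](CC)(CC)CC)C(=O)O | intermediate
9 | 5α-hydroxy-1β,2α,6β-tris(triethylsilyloxy)cyclohex-3-ene-6α-carboxylic acid | CC[Si](CC)(CC)O[C@H]1[C@H](O[Si](CC)(CC)CC)C=C[C@H](O)[C@]1(O[Si](CC)(CC)CC)C(=O)O | intermediate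
10 | methyl 5α-hydroxy-1β,2α,6β-tris(triethylsilyloxy)cyclohex-3-ene-6α-carboxylate | CC[Si](CC)(CC)O[C@H]1[C@H](O[Si](CC)(CC)CC)C=C[C@H](O)[C@]1(O[Si](CC)(CC)CC)C(=O)OC | intermediate
11 | methyl 1β,2α,6β-tris(triethylsilyloxy)-5α-(triisopropylsilyloxy)cyclohex-3-ene-6α-carboxylate | CC[Si](CC)(CC)O[C@H]1[C@H](O[Si](CC)(CC)CC)C=C[C@H](O[Si](C(C)C)(C(C)C)C(C)C)[C@]1(O[Si](CC)(CC)CC)C(=O)OC | intermediate
12 | methyl 1β,2α,6β-trihydroxy-5α-(triisopropylsilyloxy)cyclohex-3-ene-6α-carboxylate | O[C@H]1[C@H](O)C=C[C@H](O[Si](C(C)C)(C(C)C)C(C)C)[C@]1(O)C(=O)OC | intermediate (not isolated)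
13 | methyl 2α-hydroxy-1β,6β-O-isopropylidene-5α-(triisopropylsilyloxy)cyclohex-3-ene-6α-carboxylate | CC1(C)O[C@H]2[C@H](O)C=C[C@H](O[Si](C(C)C)(C(C)C)C(C)C)[C@]2(O1)C(=O)OC | intermediate
14 | 6α-(hydroxymethyl)-1β,6β-O-isopropylidene-5α-(triisopropylsilyloxy)cyclohex-3-en-2α-ol | CC1(C)O[C@H]2[C@H](O)C=C[C@H](O[Si](C(C)C)(C(C)C)C(C)C)[C@]2(O1)CO | intermediate
15 | benzoyl chloride | O=C(Cl)c1ccccc1 | starting material
16 | 2α-benzoyloxy-6α-(benzoyloxymethyl)-1β,6β-O-isopropylidene-5α-(triisopropylsilyloxy)cyclohex-3-ene | CC1(C)O[C@H]2[C@H](OC(=O)c3ccccc3)C=C[C@H](O[Si](C(C)C)(C(C)C)C(C)C)[C@]2(O1)COC(=O)c1ccccc1 | intermediate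
17 | 2α-benzoyloxy-6α-(benzoyloxymethyl)-5α-(triisopropylsilyloxy)cyclohex-3-ene-1β,6β-diol | O[C@H]1[C@H](OC(=O)c2ccccc2)C=C[C@H](O[Si](C(C)C)(C(C)C)C(C)C)[C@]1(O)COC(=O)c1ccccc1 | intermediate
18 | acetic anhydride | CC(=O)OC(C)=O | starting material
19 | 1β-acetoxy-2α-benzoyloxy-6α-(benzoyloxymethyl)-5α-(triisopropylsilyloxy)cyclohex-3-en-6β-ol | CC(=O)O[C@H]1[C@H](OC(=O)c2ccccc2)C=C[C@H](O[Si](C(C)C)(C(C)C)C(C)C)[C@]1(O)COC(=O)c1ccccc1 | intermediate
20 | HY-N2634, 1β-acetoxy-2α-benzoyloxy-6α-(benzoyloxymethyl)cyclohex-3-ene-5α,6β-diol; (1S,2R,5S,6R) in the numbering used here | CC(=O)O[C@H]1[C@H](OC(=O)c2ccccc2)C=C[C@H](O)[C@]1(O)COC(=O)c1ccccc1 | target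

**Step count and risk**

Total steps: 13. Longest linear sequence: 13 steps (fully linear from 1).

Steps most likely to fail:

Step 4. Three processes may defeat it. The C3 silyloxy group may be expelled from the lactone enolate before O-silylation; the axial-rich ring conformer favoured by three vicinal silyl ethers aligns this bond with the enolate. The amide base may attack boron, or the allylboronate may lose boron at 90 °C. The shift may be slowed by the contact between the boron substituent and the C2 silyloxy group in the boat, so that the ketene acetal decays first. The fallback places the oxygen on the alkene before the rearrangement, so that no boron enters the sigmatropic step and the donor at the allyl terminus speeds it. It sets out from 5 and returns at 9. Oxidative coupling of the alkenylboronate with 4-methoxybenzyl alcohol mediated by Cu(OAc)2 (Et3N, molecular sieves, air, CH2Cl2; Chan–Lam-type etherification with retention of alkene geometry) should give the (E)-enol ether lactone F1. LiN(iPr)2 with Me3SiCl at −78 °C should give its trimethylsilyl ketene acetal F2. On warming, this should rearrange through the same boat to the trimethylsilyl ester F3, which is hydrolysed on work-up to the 5α-(4-methoxybenzyloxy) acid F4. Oxidative removal of the 4-methoxybenzyl group with 2,3-dichloro-5,6-dicyano-1,4-benzoquinone in wet CH2Cl2 should then give hydroxy acid 9.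

Step 2. The amine base may cause β-elimination of the C4 silyloxy group or epimerisation at C5 of the α-oxygenated aldehyde; epimerisation would put the alkene on the wrong lactone face. The sulfonium reagent may also discriminate poorly between primary and secondary silyl ethers. The fallback separates deprotection from oxidation and avoids amine base. It sets out from 2 and returns at 3. HF·pyridine buffered with pyridine in THF at 0 °C should cleave only the primary silyl ether and give 2,3,4-tris-O-(triethylsilyl)-D-glucono-1,5-lactone F5. Dess–Martin periodinane with NaHCO3 in CH2Cl2 should then oxidise the primary alcohol to aldehyde 3.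

Step 8. Cleavage of the tertiary triethylsilyl ether may lag behind, the triisopropylsilyl ether may be partly lost in the acid, or the acetal may close slowly on the hindered tertiary hydroxyl. The fallback gives up the acetal and differentiates C1–OH from C2–OH by steric hindrance alone. It sets out from 11 and returns at 17. LiAlH4 in THF at 0 °C should reduce the ester to the 6α-(hydroxymethyl) tris(triethylsilyl) ether F6. p-Toluenesulfonic acid in MeOH should remove the three triethylsilyl ethers to give the 5α-silyloxy tetraol F7. Benzoyl chloride (2.1 equiv) with pyridine in CH2Cl2 at −40 °C should then acylate the primary C7–OH and, of the two secondary hydroxyls, the allylic C2–OH in preference to the C1–OH beside the quaternary C6, giving diol 17.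

**Further compounds**

F1 | step 4 | (E)-6,7-dideoxy-7-(4-methoxybenzyloxy)-2,3,4-tris-O-(triethylsilyl)-D-gluco-hept-6-enono-1,5-lactone | O=C1O[C@H](/C=C/OCc2ccc(OC)cc2)[C@@H](O[Si](CC)(CC)CC)[C@H](O[Si](CC)(CC)CC)[C@H]1O[Si](CC)(CC)CC
F2 | step 4 | trimethylsilyl ketene acetal of F1 | C[Si](C)(C)OC1=C(O[Si](CC)(CC)CC)[C@@H](O[Si](CC)(CC)CC)[C@H](O[Si](CC)(CC)CC)[C@@H](/C=C/OCc2ccc(OC)cc2)O1
F3 | step 4 | trimethylsilyl ester of F4 | CC[Si](CC)(CC)O[C@H]1[C@H](O[Si](CC)(CC)CC)C=C[C@H](OCc2ccc(OC)cc2)[C@]1(O[Si](CC)(CC)CC)C(=O)O[Si](C)(C)C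
F4 | step 4 | 5α-(4-methoxybenzyloxy)-1β,2α,6β-tris(triethylsilyloxy)cyclohex-3-ene-6α-carboxylic acid | CC[Si](CC)(CC)O[C@H]1[C@H](O[Si](CC)(CC)CC)C=C[C@H](OCc2ccc(OC)cc2)[C@]1(O[Si](CC)(CC)CC)C(=O)O
F5 | step 2 | 2,3,4-tris-O-(triethylsilyl)-D-glucono-1,5-lactone | O=C1O[C@H](CO)[C@@H](O[Si](CC)(CC)CC)[C@H](O[Si](CC)(CC)CC)[C@H]1O[Si](CC)(CC)CC
F6 | step 8 | 6α-(hydroxymethyl)-1β,2α,6β-tris(triethylsilyloxy)-5α-(triisopropylsilyloxy)cyclohex-3-ene | CC[Si](CC)(CC)O[C@H]1[C@H](O[Si](CC)(CC)CC)C=C[C@H](O[Si](C(C)C)(C(C)C)C(C)C)[C@]1(O[Si](CC)(CC)CC)CO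
F7 | step 8 | 6α-(hydroxymethyl)-5α-(triisopropylsilyloxy)cyclohex-3-ene-1β,2α,6β-triol | O[C@H]1[C@H](O)C=C[C@H](O[Si](C(C)C)(C(C)C)C(C)C)[C@]1(O)CO
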